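## Retrosynthetic overview

1. Numbering: ring A (dihydropyran) is C1(acetal)–O2–C3=C4–C5–C11. Ring B (cycloheptane) is C5–C6–C7–C8–C9–C10–C11. Ring C (cyclopropane) is C6–C7–C12. Ring D (oxepane) is C12–C14–O–C15–C4–C5–C6. C13 is the CH2OAc on C12. β is the face of ring B that carries C12; α is the face that carries C4, C1 and the C10 hydroxyl.
2. Feature: take away C1 and C3 and make C4 a symmetrical ketal, and ring B with C5 as its only sp3 carbon is a 7-substituted cycloheptatriene. Its mirror plane (through C5 and the C8–C9 midpoint) makes C6=C7 and C11=C10 enantiotopic, and C12 can hang from C4 through the later C15–O–C14 bridge.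
3. Ring A goes back to a C1/C3 dialdehyde. C3 comes from a Wittig reaction at the C4 ketone. C1, the C10 methyl and the C10 hydroxyl come from a C11 enone made from the diene that the key step leaves.
4. Rings C and D are cut together. C12–C6 and C12–C7 form by addition of a C12 carbene (diazomalonate) to C6=C7, and ring D is the tether ring (C14 lactone, later taken down to the ether). The precursor is built from the tropylium ion (ring B), a dimethoxyacetate (C4, C15) and a malonic half ester (C12–C14).
5. Order of ring formation: B (bought as the seven-carbon cation), then C and D in one step, then A.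

Key step: step 5

Assumption 1: the sense of induction of Rh2(S-NTTL)4 on this substrate cannot be predicted. The S catalyst is written; if it favours C11=C10, the R catalyst is used instead.

Assumption 2: transient stereo-elements (C10/C11 in 17–19, C4 in 31, the C3=C4 geometry in 29 and 30) are drawn as expected or left open. All of them are erased later.

Design remark: no acid meets a cycloheptatriene that has a carbonyl or cationic C4, because this aromatises through the norcaradiene. Both C12 carbonyl groups are removed before a ketone is placed next to C5, because a C5 enolate would open an acceptor-substituted cyclopropane.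

## Route

Step 1
Reactants: 1 tropylium tetrafluoroborate; 2 methyl dimethoxyacetate
Product: 4 methyl 2-(cyclohepta-2,4,6-trien-1-yl)-2,2-dimethoxyacetate, via lithium enolate 3 (not isolated)
Conditions: LiN(iPr)2, THF, −78 °C; then solid 1, −78 °C to 0 °C
Reagents that add atoms: none
Why: Cation–enolate combination, in which ester enolates attack the tropylium ion at carbon to give 7-substituted cycloheptatrienes, and bringing C4 in as a ready-made ketal nucleophile avoids ketalising a 7-acylcycloheptatriene under acid.

Step 2
Reactants: 4 methyl 2-(cyclohepta-2,4,6-trien-1-yl)-2,2-dimethoxyacetate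
Product: 5 2-(cyclohepta-2,4,6-trien-1-yl)-2,2-dimethoxyethanol (C15 carbinol)
Conditions: LiAlH4, Et2O, 0 °C
Reagents that add atoms: none
Why: Standard hydride reduction of an ester to the primary alcohol, to which the triene and the ketal are inert.

Step 3
Reactants: 5 2-(cyclohepta-2,4,6-trien-1-yl)-2,2-dimethoxyethanol; 6 mono-tert-butyl malonate
Product: 7 tert-butyl 2-(cyclohepta-2,4,6-trien-1-yl)-2,2-dimethoxyethyl malonate
Conditions: DCC, DMAP (cat.), CH2Cl2, 0 °C to rt
Reagents that add atoms: none
Why: Steglich esterification acylates the neopentyl-type C15 alcohol under neutral conditions that leave the ketal and the triene alone.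

Step 4
Reactants: 7 mixed malonate
Product: 8 tert-butyl 2-(cyclohepta-2,4,6-trien-1-yl)-2,2-dimethoxyethyl 2-diazomalonate (achiral precursor of the key step)
Conditions: 4-acetamidobenzenesulfonyl azide, Et3N, MeCN, 0 °C to rt
Reagents that add atoms: 4-acetamidobenzenesulfonyl azide CC(=O)Nc1ccc(cc1)S(=O)(=O)N=[N+]=[N-]
Why: Regitz diazo transfer to the malonate CH2, the only acidic position, for which triethylamine is a sufficient base.

Step 5
Reactants: 8 diazomalonate
Product: 10 tricyclic lactone with rings B C D (C14 lactone endo; C13 tert-butyl ester exo; C4 dimethyl ketal; C8=C9–C10=C11 diene; H5 anti to H6), via dirhodium carbene 9 (not isolated)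
Conditions: Rh2(S-NTTL)4 (dirhodium tetrakis[N-(1,8-naphthaloyl)-(S)-tert-leucinate], 1 mol %), 4 Å sieves, CH2Cl2, 40 °C, 8 added by syringe pump over 8 h
Reagents that add atoms: none
Why: Loss of N2 at the axial site of the dirhodium tetracarboxylate gives the electrophilic carbene 9, which adds in a concerted, asynchronous [2+1] manner to the nearest ring alkene; the closest known reactions are enantioselective intramolecular cyclopropanations of diazoacetates and diazomalonates that desymmetrise dienes, and carbene additions inside cycloheptatrienyl diazo ketones. Ring C closes by the [2+1] addition (C12–C6 and C12–C7) and ring D closes as the seven-membered tether ring C12–C14–O–C15–C4–C5–C6, with the geminal methoxy groups at C4 helping the ester to fold. C6 and C7 are set cis by the suprafacial addition, and C5 becomes stereogenic through the choice of alkene. Its H5/H6 anti relation should follow because in the boat cycloheptatriene C4 is equatorial and lies in the plane of C6=C7, so the tether curls onto the outward face that carries the axial H5, while C12 is fixed because the tether can place C14 only endo (cis to C5), which leaves the tert-butyl ester exo. The choice between C6=C7 and C11=C10 is left to the chiral pocket of the catalyst, and the bulky tert-butyl ester widens the difference between the two carbene substituents. Chemoselectivity rests on the substrate, since C4 has no hydrogen (no γ-lactone by C–H insertion), there is no ketone oxygen (no carbonyl ylide), C8=C9 is out of reach and slow addition suppresses dimer, so attack on a methoxy oxygen and insertion into C5–H remain the competing paths.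

Step 6
Reactants: 10 tricyclic lactone
Product: 11 diol (C14H2OH endo on C12; C15H2OH on C4; tert-butyl ester and diene kept)
Conditions: LiBH4, THF, 0 °C to rt
Reagents that add atoms: none
Why: Chemoselective hydride reduction, in which LiBH4 reduces the seven-membered lactone but not the hindered tert-butyl ester, so C14 and C13 stay distinguishable and one of the two acceptors that make the dienyl cyclopropane prone to heterolysis is removed at once.

Step 7
Reactants: 11 diol
Product: 12 iodo alcohol (C14H2I; C15H2OH)
Conditions: PPh3, imidazole, I2 (premixed), CH2Cl2, 0 °C to rt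
Reagents that add atoms: iodine II
Why: Garegg–Samuelsson (Appel-type) iodination, in which both hydroxyls can form alkoxyphosphonium salts but only the cyclopropylmethyl carbon C14 is open to SN2 attack, while the neopentyl C15 next to the ketal returns as the alcohol on work-up and the geminal ester suppresses ionisation at C14.

Step 8
Reactants: 12 iodo alcohol
Product: 13 oxepane tert-butyl ester (ring D reclosed as the C14–O–C15 ether; diene kept)
Conditions: NaH, THF, 0 °C to 50 °C
Reagents that add atoms: none
Why: Intramolecular Williamson etherification (7-exo-tet) between two arms that were already held together as the lactone, with no β-hydrogen at C12 for elimination.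

Step 9
Reactants: 13 oxepane tert-butyl ester
Product: 14 C13 primary alcohol
Conditions: LiAlH4, THF, 0 °C to rt
Reagents that add atoms: none
Why: Hydride reduction of the tert-butyl ester, after which the cyclopropane carries no acceptor and cannot be opened by zerovalent palladium, soft nucleophiles or a neighbouring enolate.

Step 10
Reactants: 14 C13 primary alcohol
Product: 15 C13 tert-butyldimethylsilyl ether
Conditions: TBSCl, imidazole, DMF, rt
Reagents that add atoms: tert-butyldimethylsilyl chloride CC(C)(C)[Si](C)(C)Cl
Why: Standard silylation of the only hydroxyl, so that C13–O stays distinguishable from the later C1–OH.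

Step 11
Reactants: 15 diene silyl ether
Product: 16 monoene (C8 and C9 saturated; C10=C11 kept)
Conditions: 2-nitrobenzenesulfonohydrazide, Et3N, CH2Cl2, rt, stopped after one equivalent of diimide is taken up
Reagents that add atoms: none
Why: Diimide reduction transfers H2 in a concerted syn manner without touching the vinylcyclopropane σ-frame, and it should choose C8=C9 because this alkene has an open α face next to H7 only while C10=C11 is flanked by the quaternary C4, the conjugated diene also being reduced faster than the isolated alkene of 16.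

Step 12
Reactants: 16 monoene
Product: 17 10β,11β-epoxide
Conditions: mCPBA, NaHCO3, CH2Cl2, 0 °C
Reagents that add atoms: 3-chloroperbenzoic acid OOC(=O)c1cccc(Cl)c1
Why: Prilezhaev epoxidation of the only alkene, expected anti to C4, although the face does not matter because C11 becomes a carbonyl in step 14.

Step 13
Reactants: 17 epoxide
Product: 19 allylic alcohol (C11–OH; C9=C10), via hydroxy selenide 18 (not isolated)
Conditions: (PhSe)2, NaBH4, EtOH, rt to 60 °C; then H2O2 (30 %), THF, 0 °C to rt
Reagents that add atoms: none
Why: Selenide opening followed by selenoxide syn-elimination, in which the selenolate attacks C10, the epoxide carbon remote from the branched C5, and the selenoxide eliminates away from the carbinol to place the alkene at C9=C10.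

Step 14
Reactants: 19 allylic alcohol
Product: 20 C11 enone (C11=O; C9=C10)
Conditions: Dess–Martin periodinane, NaHCO3, CH2Cl2, 0 °C to rt
Reagents that add atoms: none
Why: Dess–Martin oxidation is neutral and base-free, so the C5 stereocentre next to the new ketone is not put at risk.

Step 15
Reactants: 20 C11 enone
Product: 21 10-iodo enone
Conditions: I2, pyridine–CH2Cl2, 0 °C to rt
Reagents that add atoms: iodine II
Why: α-Iodination of a cyclic enone by conjugate addition of pyridine, iodination of the enolate and elimination, which can only place the halogen at C10.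

Step 16
Reactants: 21 10-iodo enone
Product: 22 10-methyl enone
Conditions: SnMe4, Pd2(dba)3 (5 mol %), AsPh3, CuI, NMP, 60 °C
Reagents that add atoms: tetramethylstannane C[Sn](C)(C)C
Why: Stille coupling of an α-iodo enone runs without base, so it installs the C10 methyl group without touching C5, and the acceptor-free cyclopropane is inert to the palladium catalyst.

Step 17
Reactants: 22 10-methyl enone
Product: 23 cross-conjugated diene (C11=C1H2; C10(Me)=C9)
Conditions: Cp2TiMe2, toluene, 70 °C, dark
Reagents that add atoms: dimethyltitanocene C[Ti](C)(C1C=CC=C1)C1C=CC=C1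
Why: Petasis methylenation is non-basic and tolerates hindered, enolisable ketones, ketals and silyl ethers, so C1 is attached without epimerising C5.

Step 18
Reactants: 23 cross-conjugated diene
Product: 25 homoallylic alcohol (C1H2OH α on C11; H11 β; C10(Me)=C9 kept), via B-alkyl-9-BBN 24 (not isolated)
Conditions: 9-BBN, THF, 0 °C to rt; then NaOH, H2O2, 0 °C
Reagents that add atoms: hydrogen peroxide OO
Why: Brown hydroboration–oxidation, in which 9-BBN takes the 1,1-disubstituted alkene in preference to the trisubstituted one and puts boron on C1, and allylic 1,3-strain with the methylene turns C4 onto the α face so that hydrogen reaches C11 from the β face and C1 ends up α, cis to C4.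

Step 19
Reactants: 25 homoallylic alcohol
Product: 26 9α,10α-epoxy alcohol
Conditions: VO(acac)2 (5 mol %), tBuOOH, CH2Cl2, 0 °C to rt
Reagents that add atoms: tert-butyl hydroperoxide CC(C)(C)OO
Why: Vanadium-catalysed hydroxyl-directed epoxidation of a homoallylic alcohol delivers oxygen to the face that carries C1, which sets the C10–O bond α and the C10 methyl group β.

Step 20
Reactants: 26 epoxy alcohol
Product: 27 diol (C10 tertiary alcohol α; C1H2OH)
Conditions: LiEt3BH, THF, 0 °C to 50 °C
Reagents that add atoms: none
Why: SN2 opening of a trisubstituted epoxide by hydride at the less substituted C9 keeps the C10–O bond, and the C1 alkoxide on the α face cannot deliver hydride to the backside of either C–O bond.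

Step 21
Reactants: 27 diol
Product: 28 C4 hydroxy ketone (rests largely as the five-membered C1–O–C4 hemiketal)
Conditions: Bi(OTf)3 (1 mol %), THF–H2O, rt
Reagents that add atoms: water O
Why: Lewis-acid-catalysed hydrolysis of an acyclic ketal under conditions known to spare primary silyl ethers, run only now, when C11 is sp3 and C5–H is activated by one carbonyl only.

Step 22
Reactants: 28 C4 hydroxy ketone
Product: 29 methyl enol ether (C4=C3H–OMe, E/Z mixture)
Conditions: MeOCH2PPh3Cl, KN(SiMe3)2 (excess), THF, 0 °C to rt
Reagents that add atoms: (methoxymethyl)triphenylphosphonium chloride COC[P+](c1ccccc1)(c1ccccc1)c1ccccc1.[Cl-]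
Why: Wittig methoxymethylenation, which proceeds on hemiketals through their open alkoxide form and is helped here by the electrophilic α-alkoxy ketone with a CH2 on one side, the alkene geometry being irrelevant.

Step 23
Reactants: 29 methyl enol ether
Product: 30 C1 aldehyde
Conditions: Dess–Martin periodinane, NaHCO3, CH2Cl2, 0 °C
Reagents that add atoms: none
Why: Buffered Dess–Martin oxidation of the only free primary alcohol leaves the enol ether, the tertiary alcohol and the C11 centre of the β-hydroxy aldehyde intact.

Step 24
Reactants: 30 C1 aldehyde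
Product: 32 enol-lactol (ring A closed; C1–OH, C10–OH and C13–OH free), via dialdehyde 31 (not isolated)
Conditions: aq HF (48 %), MeCN, 0 °C
Reagents that add atoms: water O
Why: Acid hydrolysis of the enol ether and of the silyl ether gives a 1,5-dialdehyde that should settle, like iridodial into nepetalactol, by ring–chain tautomerism as the cis-fused enol-lactol, because C1 and C4 are both α.

Step 25
Reactants: 32 enol-lactol
Product: 33 CNP0250836.3
Conditions: Ac2O, pyridine, CH2Cl2, 0 °C to rt
Reagents that add atoms: acetic anhydride CC(=O)OC(C)=O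
Why: Acetylation of the primary alcohol and of the equilibrating lactol, in which the tertiary C10 alcohol is too hindered to react without DMAP and the C1 acetate should take the axial position trans to C10 (anomeric effect), as in 1-O-acyl iridoids.

## Compound list

1 | tropylium tetrafluoroborate | [CH+]1C=CC=CC=C1.F[B-](F)(F)F | starting material
2 | methyl dimethoxyacetate | COC(OC)C(=O)OC | starting material
3 | lithium enolate of 2 | [Li+].[O-]C(OC)=C(OC)OC | intermediate
4 | methyl 2-(cyclohepta-2,4,6-trien-1-yl)-2,2-dimethoxyacetate | COC(=O)C(OC)(OC)C1C=CC=CC=C1 | intermediate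
5 | 2-(cyclohepta-2,4,6-trien-1-yl)-2,2-dimethoxyethanol | OCC(OC)(OC)C1C=CC=CC=C1 | intermediate
6 | mono-tert-butyl malonate | CC(C)(C)OC(=O)CC(=O)O | starting material
7 | tert-butyl 2-(cycloheptatrienyl)-2,2-dimethoxyethyl malonate | CC(C)(C)OC(=O)CC(=O)OCC(OC)(OC)C1C=CC=CC=C1 | intermediate
8 | diazomalonate, precursor of the key step | CC(C)(C)OC(=O)C(=[N+]=[N-])C(=O)OCC(OC)(OC)C1C=CC=CC=C1 | intermediate
9 | dirhodium carbene at C12 (carboxylate ligands and second rhodium not drawn) | CC(C)(C)OC(=O)C(=[Rh])C(=O)OCC(OC)(OC)C1C=CC=CC=C1 | intermediate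
10 | cyclopropane-fused cycloheptadiene lactone, product of the key step | CC(C)(C)OC(=O)[C@@]12C(=O)OCC(OC)(OC)[C@H]3C=CC=C[C@H]2[C@H]13 | intermediate
11 | C14/C15 diol, tert-butyl ester, diene | CC(C)(C)OC(=O)[C@]1(CO)[C@H]2C=CC=C[C@H](C(OC)(OC)CO)[C@@H]12 | intermediate
12 | C14 iodide, C15 alcohol | CC(C)(C)OC(=O)[C@]1(CI)[C@H]2C=CC=C[C@H](C(OC)(OC)CO)[C@@H]12 | intermediate
13 | oxepane (ring D ether) tert-butyl ester, diene | CC(C)(C)OC(=O)[C@@]12COCC(OC)(OC)[C@H]3C=CC=C[C@H]2[C@H]13 | intermediate
14 | C13 alcohol, diene | OC[C@@]12COCC(OC)(OC)[C@H]3C=CC=C[C@H]2[C@H]13 | intermediate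
15 | C13 silyl ether, diene | CC(C)(C)[Si](C)(C)OC[C@@]12COCC(OC)(OC)[C@H]3C=CC=C[C@H]2[C@H]13 | intermediate
16 | C10=C11 monoene | CC(C)(C)[Si](C)(C)OC[C@@]12COCC(OC)(OC)[C@H]3C=CCC[C@H]2[C@H]13 | intermediate
17 | 10β,11β-epoxide | CC(C)(C)[Si](C)(C)OC[C@@]12COCC(OC)(OC)[C@H]3[C@@H]4O[C@@H]4CC[C@H]2[C@H]13 | intermediate
18 | 11β-hydroxy-10α-phenylselenide | CC(C)(C)[Si](C)(C)OC[C@@]12COCC(OC)(OC)[C@H]3[C@H](O)[C@@H]([Se]c4ccccc4)CC[C@H]2[C@H]13 | intermediate
19 | C11 allylic alcohol, C9=C10 | CC(C)(C)[Si](C)(C)OC[C@@]12COCC(OC)(OC)[C@H]3[C@H](O)C=CC[C@H]2[C@H]13 | intermediate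
20 | C11 enone | CC(C)(C)[Si](C)(C)OC[C@@]12COCC(OC)(OC)[C@H]3C(=O)C=CC[C@H]2[C@H]13 | intermediate
21 | 10-iodo enone | CC(C)(C)[Si](C)(C)OC[C@@]12COCC(OC)(OC)[C@H]3C(=O)C(I)=CC[C@H]2[C@H]13 | intermediate
22 | 10-methyl enone | CC(C)(C)[Si](C)(C)OC[C@@]12COCC(OC)(OC)[C@H]3C(=O)C(C)=CC[C@H]2[C@H]13 | intermediate
23 | C11=C1H2 / C10(Me)=C9 diene | CC(C)(C)[Si](C)(C)OC[C@@]12COCC(OC)(OC)[C@H]3C(=C)C(C)=CC[C@H]2[C@H]13 | intermediate
24 | B-(C1)-alkyl-9-borabicyclo[3.3.1]nonane | CC(C)(C)[Si](C)(C)OC[C@@]12COCC(OC)(OC)[C@H]3[C@@H](CB4C5CCCC4CCC5)C(C)=CC[C@H]2[C@H]13 | intermediate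
25 | homoallylic alcohol (C1H2OH α) | CC(C)(C)[Si](C)(C)OC[C@@]12COCC(OC)(OC)[C@H]3[C@@H](CO)C(C)=CC[C@H]2[C@H]13 | intermediate
26 | 9α,10α-epoxy alcohol | CC(C)(C)[Si](C)(C)OC[C@@]12COCC(OC)(OC)[C@H]3[C@@H](CO)[C@@]4(C)O[C@H]4C[C@H]2[C@H]13 | intermediate
27 | C1/C10 diol, C4 ketal | CC(C)(C)[Si](C)(C)OC[C@@]12COCC(OC)(OC)[C@H]3[C@@H](CO)[C@@](C)(O)CC[C@H]2[C@H]13 | intermediate
28 | C4 hydroxy ketone (drawn open; hemiketal with C1–OH in solution) | CC(C)(C)[Si](C)(C)OC[C@@]12COCC(=O)[C@H]3[C@@H](CO)[C@@](C)(O)CC[C@H]2[C@H]13 | intermediate
29 | C4=C3H–OMe enol ether (E/Z) | CC(C)(C)[Si](C)(C)OC[C@@]12COCC(=COC)[C@H]3[C@@H](CO)[C@@](C)(O)CC[C@H]2[C@H]13 | intermediate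
30 | C1 aldehyde, enol ether | CC(C)(C)[Si](C)(C)OC[C@@]12COCC(=COC)[C@H]3[C@@H](C=O)[C@@](C)(O)CC[C@H]2[C@H]13 | intermediate
31 | C1/C3 dialdehyde (C4 epimers) | OC[C@@]12COCC(C=O)[C@H]3[C@@H](C=O)[C@@](C)(O)CC[C@H]2[C@H]13 | intermediate
32 | enol-lactol triol | OC[C@@]12COCC3=CO[C@H](O)[C@@H]4[C@H]3[C@@H]1[C@@H]2CC[C@]4(C)O | intermediate
33 | CNP0250836.3 | CC(=O)OC[C@@]12COCC3=CO[C@H](OC(C)=O)[C@@H]4[C@H]3[C@@H]1[C@@H]2CC[C@]4(C)O | target

## Step count and risks

Total step count: 25. Longest linear sequence: 25 (all building blocks are bought).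

**Step 5.** What may go wrong: the catalyst may discriminate weakly between the two enantiotopic ring alkenes, and part of the carbene may be lost to attack on a methoxy oxygen or to insertion into C5–H.

Fallback (resolution through covalent diastereomers instead of catalyst control): the material of low enantiomeric purity is carried unchanged through steps 6 to 9. The fallback sets out from 14. Acylation with (1S)-camphanic chloride and pyridine gives the camphanate F1 and, from the antipode, the diastereomeric camphanate F2. The two are separated by crystallisation or chromatography. LiOH in aqueous THF cleaves F1, and the route is rejoined at enantiopure 14.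

**Step 11.** What may go wrong: site selection between the two alkenes of the diene may be poor, and over-reduction may occur.

Fallback (1,4-oxygenation, which does not have to choose between the alkenes): this sets out from 15.
- Singlet oxygen (O2, tetraphenylporphyrin, light, CH2Cl2, −20 °C) adds across C8 and C11, anti to the cyclopropane, to give the endoperoxide F3.
- PPh3 attacks the less hindered oxygen on C8, and the C11 alkoxide closes in SN2′ fashion to the vinyl epoxide F4.
- Pd(PPh3)4 (zerovalent palladium, harmless now that the cyclopropane has no acceptor) isomerises F4 to the β,γ-enone F5.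
- DBU moves the alkene into conjugation, and the route is rejoined at 20.

**Step 24.** What may go wrong: the dialdehyde may be diverted into other acetals through the C10 hydroxyl, the β-alkoxy group may be lost at C15, or the lactol may erode in acid.

Fallback (ring A closed at the lactone level, then reduced): this sets out from 30.
- Pinnick oxidation (NaClO2, NaH2PO4, 2-methyl-2-butene) gives the carboxylic acid F6.
- Catalytic TsOH in toluene adds the acid to the enol ether and expels methanol to give the enol lactone F7.
- iBu2AlH at −78 °C reduces F7, as nepetalactone is reduced to nepetalactol, to the silylated lactol F8.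
- HF·pyridine removes the silyl group, and the route is rejoined at 32.

## Further compounds

F1 | step 5 | (1S)-camphanate of 14 | O=C(OC[C@@]12COCC(OC)(OC)[C@H]3C=CC=C[C@H]2[C@H]13)[C@@]45CC[C@@](C)(C(=O)O4)C5(C)C
F2 | step 5 | (1S)-camphanate of the antipode of 14 | O=C(OC[C@]12COCC(OC)(OC)[C@@H]3C=CC=C[C@@H]2[C@@H]13)[C@@]45CC[C@@](C)(C(=O)O4)C5(C)C
F3 | step 11 | 8α,11α-endoperoxide, C9=C10 | CC(C)(C)[Si](C)(C)OC[C@@]12COCC(OC)(OC)[C@H]3[C@@H]4C=C[C@@H](OO4)[C@H]2[C@H]13
F4 | step 11 | 10α,11α-epoxide, C8=C9 | CC(C)(C)[Si](C)(C)OC[C@@]12COCC(OC)(OC)[C@H]3[C@H]4O[C@H]4C=C[C@H]2[C@H]13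
F5 | step 11 | C11 ketone, C8=C9 (β,γ-enone) | CC(C)(C)[Si](C)(C)OC[C@@]12COCC(OC)(OC)[C@H]3C(=O)CC=C[C@H]2[C@H]13
F6 | step 24 | C1 carboxylic acid, enol ether | CC(C)(C)[Si](C)(C)OC[C@@]12COCC(=COC)[C@H]3[C@@H](C(=O)O)[C@@](C)(O)CC[C@H]2[C@H]13
F7 | step 24 | ring A enol lactone, C13 silyl ether | CC(C)(C)[Si](C)(C)OC[C@@]12COCC3=COC(=O)[C@@H]4[C@H]3[C@@H]1[C@@H]2CC[C@]4(C)O
F8 | step 24 | ring A enol-lactol, C13 silyl ether | CC(C)(C)[Si](C)(C)OC[C@@]12COCC3=CO[C@H](O)[C@@H]4[C@H]3[C@@H]1[C@@H]2CC[C@]4(C)O
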